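**Plan**
- Cuts: first O1–C8a of the dihydropyran ring, which takes the chroman back to a tertiary alcohol on a hydroquinone dimethyl ether. Then C2–C1', the bond between the fully substituted ring carbon and the first CH2 of the C16 side chain.
- Enabling feature: C2 carries O1, a methyl group, C3 and C1'. Because it bears oxygen, it maps back onto the carbinol C–H of a 4-arylbutan-2-ol. A hindered benzoate on that carbinol acidifies the C–H and later leaves, while boron holds the place of O1.
- Forward order: phytol is trimmed to the C16 boronic ester (5 steps), and 1,4-dimethoxy-2,5-dimethylbenzene plus (R)-propylene oxide give the benzoate (3 steps). The two are joined by lithiation–borylation with a 1,2-metallate shift and oxidation. The heterocycle is closed last (quinone, reduction, acid).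
- Stereochemistry: C4' and C8' come unchanged from natural phytol. C2 comes from (R)-propylene oxide through Mitsunobu inversion, retentive lithiation and borylation, invertive 1,2-migration, retentive oxidation, and a ring closure that leaves the C2–O bond intact.

Key step: step 9

Assumption: commercial phytol of natural origin has the (7R,11R) configuration. Any Z isomer in it gives the same ketone on ozonolysis.

Step 1
Reactants: 1 (2E,7R,11R)-3,7,11,15-tetramethylhexadec-2-en-1-ol (natural phytol)
Product: 2 (6R,10R)-6,10,14-trimethylpentadecan-2-one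
Conditions: O3, CH2Cl2/MeOH, −78 °C; then Me2S, −78 °C to rt
Reagents that add atoms: ozone, [O-][O+]=O
Why: Criegee ozonolysis with reductive work-up cleaves the only C=C bond and leaves the two remote methyl-bearing stereocentres unchanged.

Step 2
Reactants: 2 (6R,10R)-6,10,14-trimethylpentadecan-2-one
Product: 3 (4R,8R)-4,8,12-trimethyltridecyl acetate
Conditions: mCPBA (2 equiv), CF3CO2H (1 equiv), CH2Cl2, 0 °C to rt, dark
Reagents that add atoms: mCPBA (3-chloroperoxybenzoic acid), OOC(=O)c1cccc(Cl)c1
Why: In this Baeyer–Villiger oxidation the primary alkyl group migrates in preference to methyl, so oxygen enters between the carbonyl carbon and the chain and trims it to the C16 unit, with acid co-catalysis as the known remedy for slow acyclic methyl ketones.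

Step 3
Reactants: 3 (4R,8R)-4,8,12-trimethyltridecyl acetate
Product: 4 (4R,8R)-4,8,12-trimethyltridecan-1-ol
Conditions: K2CO3 (0.2 equiv), MeOH, rt
Reagents that add atoms: none
Why: Base-catalysed transesterification of a primary acetate is mild and cannot touch the stereocentres.

Step 4
Reactants: 4 (4R,8R)-4,8,12-trimethyltridecan-1-ol
Product: 5 (4R,8R)-1-bromo-4,8,12-trimethyltridecane
Conditions: CBr4, PPh3, CH2Cl2, 0 °C
Reagents that add atoms: tetrabromomethane, BrC(Br)(Br)Br
Why: In the Appel reaction bromide displaces the alkoxyphosphonium group at the primary carbon by SN2 under neutral conditions.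

Step 5
Reactants: 5 (4R,8R)-1-bromo-4,8,12-trimethyltridecane
Product: 6 5,5-dimethyl-2-[(4S,8R)-4,8,12-trimethyltridecyl]-1,3,2-dioxaborinane
Conditions: bis(neopentyl glycolato)diboron, CuI (10 mol %), PPh3 (13 mol %), LiOMe (2 equiv), DMF, rt
Reagents that add atoms: bis(neopentyl glycolato)diboron, CC1(C)COB(OC1)B1OCC(C)(C)CO1
Why: Copper-catalysed borylation of an unactivated primary alkyl bromide with a diboron reagent gives the slim neopentyl glycol ester that the hindered carbanion of step 9 needs, and the descriptor at C4 changes from R to S only because boron ranks below carbon.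

Step 6
Reactants: 7 1,4-dimethoxy-2,5-dimethylbenzene
Product: 8 1-(chloromethyl)-2,5-dimethoxy-3,6-dimethylbenzene
Conditions: (CH2O)n (1.0 equiv), conc. aq. HCl, HCl (g), 1,4-dioxane, 50 °C
Reagents that add atoms: paraformaldehyde (as formaldehyde), C=O; hydrogen chloride, Cl
Why: In this Blanc chloromethylation the two free ring positions of 7 are equivalent, so only one monochloromethyl compound is possible, and limiting formaldehyde together with the mildly deactivating CH2Cl group should hold back a second substitution.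

Step 7
Reactants: 8 1-(chloromethyl)-2,5-dimethoxy-3,6-dimethylbenzene; 9 (R)-2-methyloxirane ((R)-propylene oxide)
Product: 11 (2R)-4-(2,5-dimethoxy-3,6-dimethylphenyl)butan-2-ol, via benzylmagnesium chloride 10 (not isolated)
Conditions: Mg turnings, THF, 0 °C, slow addition of 8; then CuI (10 mol %), 9, −30 to 0 °C; aqueous quench
Reagents that add atoms: none
Why: Copper-catalysed SN2 opening of a terminal epoxide by a benzylic Grignard reagent occurs at the unsubstituted carbon, so the C–O stereocentre of 9 is carried over unchanged as (R).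

Step 8
Reactants: 11 (2R)-4-(2,5-dimethoxy-3,6-dimethylphenyl)butan-2-ol
Product: 12 (2S)-4-(2,5-dimethoxy-3,6-dimethylphenyl)butan-2-yl 2,4,6-triisopropylbenzoate
Conditions: 2,4,6-triisopropylbenzoic acid, PPh3, DIAD, THF, 0 °C to rt
Reagents that add atoms: 2,4,6-triisopropylbenzoic acid, CC(C)c1cc(C(C)C)c(C(=O)O)c(C(C)C)c1
Why: Mitsunobu esterification installs the hindered benzoate by SN2 inversion, giving the (S)-ester and avoiding acylation with a very hindered acid chloride.

Step 9
Reactants: 12 (2S)-4-(2,5-dimethoxy-3,6-dimethylphenyl)butan-2-yl 2,4,6-triisopropylbenzoate; 6 5,5-dimethyl-2-[(4S,8R)-4,8,12-trimethyltridecyl]-1,3,2-dioxaborinane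
Product: 16 (3R,7R,11R)-1-(2,5-dimethoxy-3,6-dimethylphenyl)-3,7,11,15-tetramethylhexadecan-3-ol, via lithiated benzoate 13 (not isolated), via boronate complex 14 (not isolated), via tertiary boronic ester 15 (not isolated)
Conditions: s-BuLi (1.6 equiv), TMEDA (6 equiv), cyclopentyl methyl ether, −60 °C, 2 h; then 6 (1.7 equiv), −60 °C to rt, then 50 °C; then 2 M NaOH, 30% H2O2, THF, 0 °C to rt
Reagents that add atoms: hydrogen peroxide, OO
Why: s-BuLi/TMEDA pre-complexes to the benzoate carbonyl and removes the carbinol C–H with retention, giving the chelated, configurationally stable tertiary α-oxyalkyllithium 13, which adds to the boron atom of 6 with retention to give boronate 14. On warming, the C16 alkyl group migrates from boron to carbon antiperiplanar to the departing triisopropylbenzoate (stereospecific 1,2-metallate rearrangement, inversion at carbon), which forms the C2–C1' bond and the fully substituted centre in one event, and basic H2O2 then replaces boron by oxygen with retention. The closest known reaction type is the lithiation–borylation of secondary dialkyl 2,4,6-triisopropylbenzoates (4-arylbutan-2-yl esters are standard substrates) with neopentyl glycol alkylboronic esters, a reagent-controlled relative of the Matteson homologation. No ring is closed. The one new stereocentre, C2, is controlled solely by the (S)-carbinol centre of 12 through the sequence retention, retention, inversion, retention, which leads to (3R)-16, while C4' and C8' are spectators. The step needs deprotonation at the carbinol C–H rather than at the lone ring C–H, the aryl methyl groups or ArCH2, and migration of carbon rather than a glycol oxygen: the first is secured by the five-membered Li–O=C chelate and the weak directing power of the flanked methoxy groups at −60 °C, the second by the antiperiplanar alignment and the poor migratory aptitude of oxygen ligands, while the triisopropylphenyl group shields the ester carbonyl from attack.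

Step 10
Reactants: 16 (3R,7R,11R)-1-(2,5-dimethoxy-3,6-dimethylphenyl)-3,7,11,15-tetramethylhexadecan-3-ol
Product: 17 2-[(3R,7R,11R)-3-hydroxy-3,7,11,15-tetramethylhexadecyl]-3,6-dimethylcyclohexa-2,5-diene-1,4-dione (β-tocopherylquinone)
Conditions: (NH4)2Ce(NO3)6 (2.5 equiv), MeCN/H2O, 0 °C
Reagents that add atoms: water, O
Why: Oxidative demethylation of a hydroquinone dimethyl ether by tetravalent cerium gives the p-quinone, with water supplying the carbonyl oxygens, and the tertiary alcohol and saturated chain are inert.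

Step 11
Reactants: 17 2-[(3R,7R,11R)-3-hydroxy-3,7,11,15-tetramethylhexadecyl]-3,6-dimethylcyclohexa-2,5-diene-1,4-dione
Product: 19 (2R)-2,5,8-trimethyl-2-[(4R,8R)-4,8,12-trimethyltridecyl]-3,4-dihydro-2H-chromen-6-ol ((2R,4'R,8'R)-β-tocopherol), via hydroquinone 18 (not isolated)
Conditions: H2 (1 atm), Pd/C, MeOH, rt; filtration under Ar; then conc. HCl (cat.), MeOH, 50 °C, Ar
Reagents that add atoms: none
Why: This is the known reductive cyclisation of tocopherylquinones, in which the tertiary hydroxyl of 18 adds to C8a of the protonated keto tautomer and water is lost from the ring carbon, so the C2–O bond should stay intact, C2 should stay (R), and only the hydroxyl ortho to the chain can close the six-membered ring.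

**Compound list**
1 | (2E,7R,11R)-3,7,11,15-tetramethylhexadec-2-en-1-ol (phytol) | OC/C=C(\C)CCC[C@H](C)CCC[C@H](C)CCCC(C)C | starting material
2 | (6R,10R)-6,10,14-trimethylpentadecan-2-one | CC(=O)CCC[C@H](C)CCC[C@H](C)CCCC(C)C | intermediate
3 | (4R,8R)-4,8,12-trimethyltridecyl acetate | CC(=O)OCCC[C@H](C)CCC[C@H](C)CCCC(C)C | intermediate
4 | (4R,8R)-4,8,12-trimethyltridecan-1-ol | OCCC[C@H](C)CCC[C@H](C)CCCC(C)C | intermediate
5 | (4R,8R)-1-bromo-4,8,12-trimethyltridecane | BrCCC[C@H](C)CCC[C@H](C)CCCC(C)C | intermediate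
6 | 5,5-dimethyl-2-[(4S,8R)-4,8,12-trimethyltridecyl]-1,3,2-dioxaborinane | CC1(C)COB(CCC[C@H](C)CCC[C@H](C)CCCC(C)C)OC1 | intermediate
7 | 1,4-dimethoxy-2,5-dimethylbenzene | COc1cc(C)c(OC)cc1C | starting material
8 | 1-(chloromethyl)-2,5-dimethoxy-3,6-dimethylbenzene | COc1cc(C)c(OC)c(CCl)c1C | intermediate
9 | (R)-2-methyloxirane | C[C@@H]1CO1 | starting material
10 | (2,5-dimethoxy-3,6-dimethylbenzyl)magnesium chloride | COc1cc(C)c(OC)c(C[Mg]Cl)c1C | intermediate
11 | (2R)-4-(2,5-dimethoxy-3,6-dimethylphenyl)butan-2-ol | C[C@@H](O)CCc1c(C)c(OC)cc(C)c1OC | intermediate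
12 | (2S)-4-(2,5-dimethoxy-3,6-dimethylphenyl)butan-2-yl 2,4,6-triisopropylbenzoate | C[C@H](OC(=O)c1c(C(C)C)cc(C(C)C)cc1C(C)C)CCc1c(C)c(OC)cc(C)c1OC | intermediate
13 | (2S)-4-(2,5-dimethoxy-3,6-dimethylphenyl)-2-lithiobutan-2-yl 2,4,6-triisopropylbenzoate | [Li][C@@](C)(OC(=O)c1c(C(C)C)cc(C(C)C)cc1C(C)C)CCc1c(C)c(OC)cc(C)c1OC | intermediate
14 | lithium boronate complex of 13 and 6 (boron bears the C16 alkyl group, the neopentyl glycolate and the (S)-α-benzoyloxy carbon) | [Li+].CC1(C)CO[B-](CCC[C@H](C)CCC[C@H](C)CCCC(C)C)(OC1)[C@@](C)(OC(=O)c1c(C(C)C)cc(C(C)C)cc1C(C)C)CCc1c(C)c(OC)cc(C)c1OC | intermediate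
15 | 2-[(3S,7R,11R)-1-(2,5-dimethoxy-3,6-dimethylphenyl)-3,7,11,15-tetramethylhexadecan-3-yl]-5,5-dimethyl-1,3,2-dioxaborinane | CC1(C)COB(OC1)[C@](C)(CCC[C@H](C)CCC[C@H](C)CCCC(C)C)CCc1c(C)c(OC)cc(C)c1OC | intermediate
16 | (3R,7R,11R)-1-(2,5-dimethoxy-3,6-dimethylphenyl)-3,7,11,15-tetramethylhexadecan-3-ol | O[C@](C)(CCC[C@H](C)CCC[C@H](C)CCCC(C)C)CCc1c(C)c(OC)cc(C)c1OC | intermediate
17 | 2-[(3R,7R,11R)-3-hydroxy-3,7,11,15-tetramethylhexadecyl]-3,6-dimethylcyclohexa-2,5-diene-1,4-dione | O[C@](C)(CCC[C@H](C)CCC[C@H](C)CCCC(C)C)CCC1=C(C)C(=O)C=C(C)C1=O | intermediate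
18 | 2-[(3R,7R,11R)-3-hydroxy-3,7,11,15-tetramethylhexadecyl]-3,6-dimethylbenzene-1,4-diol | O[C@](C)(CCC[C@H](C)CCC[C@H](C)CCCC(C)C)CCc1c(C)c(O)cc(C)c1O | intermediate
19 | (2R,4'R,8'R)-β-tocopherol | Cc1cc(O)c(C)c2c1O[C@](C)(CCC[C@H](C)CCC[C@H](C)CCCC(C)C)CC2 | target

**Step count**
Total step count: 11.
Longest linear sequence: 8 steps (steps 1–5 and 9–11).

**Steps most likely to fail**

**Step 9.**
- What may go wrong: ring or benzylic metalation next to the methoxy groups may compete with removal of the hindered carbinol C–H. Deprotonation may stay incomplete. Reversible boronate formation would lower conversion and stereospecificity. Surplus 6 ends as alcohol 4 after oxidation and can be recycled.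
- Fallback: it sets out from bromide 5 and Grignard reagent 10 and comes back at 16. It makes the same C2–C1' bond by enolate alkylation with self-regeneration of a stereocentre.
- Bromide 5 is exchanged with NaI in acetone to (4R,8R)-1-iodo-4,8,12-trimethyltridecane F1.
- (S)-Lactic acid and pivalaldehyde are condensed (p-TsOH, pentane, water separator) to (2S,5S)-2-tert-butyl-5-methyl-1,3-dioxolan-4-one F2.
- The enolate of F2 (LiN(i-Pr)2, THF/DMPU, −78 °C) should be alkylated by F1 on the face opposite the tert-butyl group. This gives (2S,5R)-2-tert-butyl-5-methyl-5-[(4R,8R)-4,8,12-trimethyltridecyl]-1,3-dioxolan-4-one F3.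
- LiAlH4 in THF reduces F3 to (2R,6R,10R)-2,6,10,14-tetramethylpentadecane-1,2-diol F4.
- TsCl in pyridine gives (2R,6R,10R)-2-hydroxy-2,6,10,14-tetramethylpentadecyl 4-methylbenzenesulfonate F5.
- K2CO3 in MeOH closes F5 to (2R)-2-methyl-2-[(4R,8R)-4,8,12-trimethyltridecyl]oxirane F6.
- Opening of F6 at its CH2 group with 10 and CuI (10 mol %) in THF gives 16.

**Step 11.**
- What may go wrong: the tertiary C2–O bond may ionise under acid, with loss of configuration at C2 or elimination to alkenes.
- Fallback: it sets out from hydroquinone 18, isolated under argon after the hydrogenation of 17, and comes back at 19. The ring is closed by aryl–oxygen bond formation under basic conditions, so the C2–O bond is never at risk.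
- TBSCl (1.0 equiv) and imidazole in DMF at 0 °C should silylate the less hindered hydroxyl. This gives 4-[(tert-butyldimethylsilyl)oxy]-2-[(3R,7R,11R)-3-hydroxy-3,7,11,15-tetramethylhexadecyl]-3,6-dimethylphenol F7.
- PhNTf2 and Cs2CO3 in DMF convert the remaining phenol to 4-[(tert-butyldimethylsilyl)oxy]-2-[(3R,7R,11R)-3-hydroxy-3,7,11,15-tetramethylhexadecyl]-3,6-dimethylphenyl trifluoromethanesulfonate F8.
- Intramolecular Buchwald–Hartwig etherification (Pd(OAc)2, 2-(di-tert-butylphosphino)-1,1'-binaphthyl, Cs2CO3, toluene, 80 °C) gives the O-tert-butyldimethylsilyl ether of (2R,4'R,8'R)-β-tocopherol F9.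
- Bu4NF in THF releases 19.

**Step 7.**
- What may go wrong: Wurtz-type homocoupling may occur during magnesium insertion into the electron-rich benzylic chloride. Double chloromethylation in step 6 would make the supply problem worse.
- Fallback: it sets out from 7, bypasses 8 and 10, and comes back at 11. The stereocentre comes from an enzyme instead of the chiral pool.
- N-Iodosuccinimide with catalytic CF3CO2H in MeCN gives 1-iodo-2,5-dimethoxy-3,6-dimethylbenzene F10.
- Jeffery–Heck arylation of but-3-en-2-ol (Pd(OAc)2, Bu4NCl, NaHCO3, DMF, 60 °C) proceeds with β-hydride elimination towards the carbinol and tautomerisation. It gives 4-(2,5-dimethoxy-3,6-dimethylphenyl)butan-2-one F11.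
- An (R)-selective alcohol dehydrogenase of the Lactobacillus type (NADP+, i-PrOH, buffer, 30 °C) should reduce this methyl ketone to 11.

Further compounds
F1 | step 9 | (4R,8R)-1-iodo-4,8,12-trimethyltridecane | ICCC[C@H](C)CCC[C@H](C)CCCC(C)C
F2 | step 9 | (2S,5S)-2-tert-butyl-5-methyl-1,3-dioxolan-4-one | CC(C)(C)[C@@H]1OC(=O)[C@H](C)O1
F3 | step 9 | (2S,5R)-2-tert-butyl-5-methyl-5-[(4R,8R)-4,8,12-trimethyltridecyl]-1,3-dioxolan-4-one | CC(C)(C)[C@@H]1OC(=O)[C@@](C)(CCC[C@H](C)CCC[C@H](C)CCCC(C)C)O1
F4 | step 9 | (2R,6R,10R)-2,6,10,14-tetramethylpentadecane-1,2-diol | O[C@](C)(CCC[C@H](C)CCC[C@H](C)CCCC(C)C)CO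
F5 | step 9 | (2R,6R,10R)-2-hydroxy-2,6,10,14-tetramethylpentadecyl 4-methylbenzenesulfonate | O[C@](C)(CCC[C@H](C)CCC[C@H](C)CCCC(C)C)COS(=O)(=O)c1ccc(C)cc1
F6 | step 9 | (2R)-2-methyl-2-[(4R,8R)-4,8,12-trimethyltridecyl]oxirane | C[C@@]1(CCC[C@H](C)CCC[C@H](C)CCCC(C)C)CO1
F7 | step 11 | 4-[(tert-butyldimethylsilyl)oxy]-2-[(3R,7R,11R)-3-hydroxy-3,7,11,15-tetramethylhexadecyl]-3,6-dimethylphenol | O[C@](C)(CCC[C@H](C)CCC[C@H](C)CCCC(C)C)CCc1c(C)c(O[Si](C)(C)C(C)(C)C)cc(C)c1O
F8 | step 11 | 4-[(tert-butyldimethylsilyl)oxy]-2-[(3R,7R,11R)-3-hydroxy-3,7,11,15-tetramethylhexadecyl]-3,6-dimethylphenyl trifluoromethanesulfonate | O[C@](C)(CCC[C@H](C)CCC[C@H](C)CCCC(C)C)CCc1c(C)c(O[Si](C)(C)C(C)(C)C)cc(C)c1OS(=O)(=O)C(F)(F)F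
F9 | step 11 | O-tert-butyldimethylsilyl ether of (2R,4'R,8'R)-β-tocopherol | Cc1cc(O[Si](C)(C)C(C)(C)C)c(C)c2c1O[C@](C)(CCC[C@H](C)CCC[C@H](C)CCCC(C)C)CC2
F10 | step 7 | 1-iodo-2,5-dimethoxy-3,6-dimethylbenzene | COc1cc(C)c(OC)c(I)c1C
F11 | step 7 | 4-(2,5-dimethoxy-3,6-dimethylphenyl)butan-2-one | CC(=O)CCc1c(C)c(OC)cc(C)c1OC
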